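**Retrosynthetic overview**

- The target comes from global desilylation of an all-cis pyranol, which comes from NaBH4 reduction (sets C4) of a 2,6-cis tetrahydropyran-4-one.
- The tetrahydropyranone is the only ring built (both benzene rings are bought) and it is closed last, after all fragments are joined. Its O1–C2 bond is made by oxa-Michael addition onto an (E)-aryl enone; the enone C3–C4 bond is made by rhodium-catalysed formyl C–H addition (hydroacylation) of a β-hydroxy aldehyde to an aryl alkyne.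
- The aryl alkyne comes from Sonogashira coupling of silylated 4-bromoguaiacol, made from catechol.
- The β-hydroxy aldehyde comes from alkene cleavage of an anti homoallylic alcohol (C6 set by Brown allylboration of an (R)-α-silyloxy aldehyde). That aldehyde comes from CuI-catalysed opening of methyl (R)-glycidate (source of C1') by the Grignard reagent of silylated 4-bromophenol.

Assumption: methyl (R)-glycidate and the B-allyldiisopinocampheylborane made from (+)-α-pinene are bought; TBSO = tert-butyldimethylsilyloxy, TIPSO = triisopropylsilyloxy; ring atoms are O1, C2 (aryl), C3, C4 (OH), C5, C6, and the side-chain carbinol is C1'.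

**Route**

Step 1
Reactants: 1 catechol
Product: 2 guaiacol (2-methoxyphenol)
Conditions: MeI (1.0 equiv), K2CO3 (1.0 equiv), acetone, reflux
Reagents that add atoms: iodomethane, CI
Why: Williamson ether synthesis on the mono-phenoxide; with one equivalent of MeI the monomethyl ether predominates and is separated from veratrole and catechol by base extraction (no stereocentre).

Step 2
Reactants: 2 guaiacol
Product: 3 4-bromo-2-methoxyphenol
Conditions: NBS (1.0 equiv), MeCN, 0 °C
Reagents that add atoms: N-bromosuccinimide, O=C1CCC(=O)N1Br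
Why: Electrophilic aromatic bromination directed by the free hydroxyl, the strongest donor, to its open para position (no stereocentre).

Step 3
Reactants: 3 4-bromo-2-methoxyphenol
Product: 4 (4-bromo-2-methoxyphenoxy)triisopropylsilane
Conditions: TIPSCl, imidazole, DMF, rt
Reagents that add atoms: chlorotriisopropylsilane, CC(C)[Si](Cl)(C(C)C)C(C)C
Why: Imidazole-promoted silyl ether formation gives a phenol protecting group that survives the later Pd, Cu, Rh, hydride and mild carbonate steps (no stereocentre).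

Step 4
Reactants: 4 (4-bromo-2-methoxyphenoxy)triisopropylsilane
Product: 5 {[3-methoxy-4-(TIPSO)phenyl]ethynyl}trimethylsilane
Conditions: HC≡CSiMe3 (1.5 equiv), PdCl2(PPh3)2 (3 mol %), CuI (5 mol %), Et3N, THF, 70 °C
Reagents that add atoms: ethynyltrimethylsilane, C#C[Si](C)(C)C
Why: Sonogashira coupling (oxidative addition of the aryl bromide to zerovalent palladium, copper acetylide transmetallation, reductive elimination); no stereocentre.

Step 5
Reactants: 5 {[3-methoxy-4-(TIPSO)phenyl]ethynyl}trimethylsilane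
Product: 6 4-ethynyl-2-methoxy-1-(TIPSO)benzene
Conditions: K2CO3 (0.2 equiv), MeOH–THF, 0 °C to rt
Reagents that add atoms: none
Why: Carbonate-catalysed methanolysis of the C(sp)–Si bond (protodesilylation), to which the hindered aryl TIPS ether is inert at this temperature (no stereocentre).

Step 6
Reactants: 7 4-bromophenol
Product: 8 (4-bromophenoxy)triisopropylsilane
Conditions: TIPSCl, imidazole, DMF, rt
Reagents that add atoms: chlorotriisopropylsilane, CC(C)[Si](Cl)(C(C)C)C(C)C
Why: Silyl ether formation masks the acidic phenol so that the aryl Grignard reagent can be made (no stereocentre).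

Step 7
Reactants: 8 (4-bromophenoxy)triisopropylsilane; 9 methyl (R)-oxirane-2-carboxylate [methyl (R)-glycidate]
Product: 11 methyl (R)-2-hydroxy-3-[4-(TIPSO)phenyl]propanoate, via aryl Grignard reagent 10 (not isolated)
Conditions: Mg turnings, THF, 40 °C; then 9, CuI (10 mol %), THF, −40 to −20 °C; aq NH4Cl
Reagents that add atoms: none
Why: Grignard formation followed by copper-catalysed epoxide ring opening (SN2 attack of the aryl cuprate at the unsubstituted C3), fast enough at −40 °C to spare the ester; the C2 stereocentre is not touched and stays (R).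

Step 8
Reactants: 11 methyl (R)-2-hydroxy-3-[4-(TIPSO)phenyl]propanoate
Product: 12 methyl (R)-2-(TBSO)-3-[4-(TIPSO)phenyl]propanoate
Conditions: TBSCl, imidazole, DMF, rt
Reagents that add atoms: tert-butylchlorodimethylsilane, CC(C)(C)[Si](C)(C)Cl
Why: Silyl ether formation under neutral imidazole conditions does not epimerise the α-centre, and the bulky non-chelating silyl group prepares the Felkin–Anh bias used in step 10.

Step 9
Reactants: 12 methyl (R)-2-(TBSO)-3-[4-(TIPSO)phenyl]propanoate
Product: 13 (R)-2-(TBSO)-3-[4-(TIPSO)phenyl]propanal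
Conditions: i-Bu2AlH (1.1 equiv), CH2Cl2, −78 °C; aq potassium sodium tartrate
Reagents that add atoms: none
Why: DIBAL half-reduction of the ester stops at the chelated tetrahedral aluminium hemiacetal at −78 °C and releases the aldehyde on work-up without loss of the (R) centre.

Step 10
Reactants: 13 (R)-2-(TBSO)-3-[4-(TIPSO)phenyl]propanal
Product: 14 (2R,3S)-2-(TBSO)-1-[4-(TIPSO)phenyl]hex-5-en-3-ol
Conditions: B-allyldiisopinocampheylborane from (+)-α-pinene (1.3 equiv), Et2O, −78 °C; then pH 7 NaH2PO4/Na2HPO4 buffer, MeOH, 30% H2O2, 0 °C to rt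
Reagents that add atoms: B-allyldiisopinocampheylborane from (+)-α-pinene, C=CCB([C@@H]1C[C@@H]2C[C@H]([C@H]1C)C2(C)C)[C@@H]1C[C@@H]2C[C@H]([C@H]1C)C2(C)C
Why: Brown asymmetric allylboration through a closed chair (Zimmerman–Traxler) transition state; the (+)-α-pinene-derived reagent adds to the Si face, which is also the Felkin–Anh face of the (R)-α-silyloxy aldehyde (matched case), and sets C3 as (S), anti to the silyloxy group.

Step 11
Reactants: 14 (2R,3S)-2-(TBSO)-1-[4-(TIPSO)phenyl]hex-5-en-3-ol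
Product: 16 (3S,4R)-4-(TBSO)-3-hydroxy-5-[4-(TIPSO)phenyl]pentanal, via triol 15 (not isolated)
Conditions: OsO4 (2 mol %), NaIO4 (4 equiv), 2,6-lutidine (2 equiv), dioxane–H2O (3:1), rt; used crude
Reagents that add atoms: sodium periodate, [Na+].[O-]I(=O)(=O)=O
Why: Lemieux–Johnson oxidation (osmium-catalysed dihydroxylation, then periodate glycol cleavage, buffered by 2,6-lutidine) removes the terminal carbon without touching the stereocentres or the silyl ethers.

Step 12
Reactants: 16 (3S,4R)-4-(TBSO)-3-hydroxy-5-[4-(TIPSO)phenyl]pentanal; 6 4-ethynyl-2-methoxy-1-(TIPSO)benzene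
Product: 18 (2R,6S)-6-{(1R)-1-(TBSO)-2-[4-(TIPSO)phenyl]ethyl}-2-[3-methoxy-4-(TIPSO)phenyl]tetrahydro-4H-pyran-4-one, via hydroxy enone 17 (not isolated)
Conditions: [Rh(cod)OH]2 (2.5 mol %), dppe (5 mol %), toluene, 50 °C, 6 (1.3 equiv) added over 3 h; then DBU (0.3 equiv), rt
Reagents that add atoms: none
Why: Proposed new method: hydroxyl-directed rhodium-catalysed alkyne hydroacylation of an aliphatic β-hydroxy aldehyde run in tandem with oxa-Michael ring closure – the C6 hydroxyl of 16 exchanges onto the Rh–OH centre, the resulting monovalent rhodium alkoxide inserts into the formyl C–H bond to give a five-membered κ2-C,O acyl hydride chelate of trivalent rhodium that is too rigid to decarbonylate, alkyne 6 inserts into Rh–H with the metal on the terminal carbon, C–C reductive elimination forms the C3–C4 bond of (E)-enone 17, and DBU then closes the ring by reversible 6-endo oxa-Michael addition through a chair that places the aryl group equatorial and cis to the C6 side chain (2R); closest known reaction type: rhodium-catalysed alkyne hydroacylation of salicylaldehydes (phenoxide chelation) with oxa-Michael closure to chroman-4-ones, and chelation-assisted hydroacylation with β-sulfanyl aldehydes.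

Step 13
Reactants: 18 (2R,6S)-6-{(1R)-1-(TBSO)-2-[4-(TIPSO)phenyl]ethyl}-2-[3-methoxy-4-(TIPSO)phenyl]tetrahydro-4H-pyran-4-one
Product: 19 (2R,4R,6S)-6-{(1R)-1-(TBSO)-2-[4-(TIPSO)phenyl]ethyl}-2-[3-methoxy-4-(TIPSO)phenyl]tetrahydro-2H-pyran-4-ol
Conditions: NaBH4, MeOH, −40 °C
Reagents that add atoms: none
Why: Hydride reduction of a conformationally fixed cis-2,6-diequatorial tetrahydropyran-4-one; the small borohydride attacks axially and gives the equatorial (4R) alcohol, all-cis.

Step 14
Reactants: 19 (2R,4R,6S)-6-{(1R)-1-(TBSO)-2-[4-(TIPSO)phenyl]ethyl}-2-[3-methoxy-4-(TIPSO)phenyl]tetrahydro-2H-pyran-4-ol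
Product: 20 (2R,4R,6S)-2-(4-hydroxy-3-methoxyphenyl)-6-[(1R)-1-hydroxy-2-(4-hydroxyphenyl)ethyl]tetrahydro-2H-pyran-4-ol (CNP0116327.2)
Conditions: Bu4NF (6 equiv), AcOH (6 equiv), THF, rt to 40 °C
Reagents that add atoms: none
Why: Fluoride-mediated desilylation, driven by the Si–F bond strength, removes both aryl TIPS ethers and the secondary TBS ether, while the acetic acid buffer keeps the phenols protonated so the benzylic C2–O bond and the stereocentres are not disturbed.

**Compound list**

1 | catechol (benzene-1,2-diol) | Oc1ccccc1O | starting material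
2 | guaiacol (2-methoxyphenol) | COc1ccccc1O | intermediate
3 | 4-bromo-2-methoxyphenol | COc1cc(Br)ccc1O | intermediate
4 | (4-bromo-2-methoxyphenoxy)triisopropylsilane | COc1cc(Br)ccc1O[Si](C(C)C)(C(C)C)C(C)C | intermediate
5 | {[3-methoxy-4-(triisopropylsilyloxy)phenyl]ethynyl}trimethylsilane | COc1cc(C#C[Si](C)(C)C)ccc1O[Si](C(C)C)(C(C)C)C(C)C | intermediate
6 | 4-ethynyl-2-methoxy-1-(triisopropylsilyloxy)benzene | COc1cc(C#C)ccc1O[Si](C(C)C)(C(C)C)C(C)C | intermediate
7 | 4-bromophenol | Oc1ccc(Br)cc1 | starting material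
8 | (4-bromophenoxy)triisopropylsilane | Brc1ccc(O[Si](C(C)C)(C(C)C)C(C)C)cc1 | intermediate
9 | methyl (R)-oxirane-2-carboxylate (methyl (R)-glycidate) | COC(=O)[C@H]1CO1 | starting material
10 | [4-(triisopropylsilyloxy)phenyl]magnesium bromide | Br[Mg]c1ccc(O[Si](C(C)C)(C(C)C)C(C)C)cc1 | intermediate
11 | methyl (R)-2-hydroxy-3-[4-(triisopropylsilyloxy)phenyl]propanoate | COC(=O)[C@H](O)Cc1ccc(O[Si](C(C)C)(C(C)C)C(C)C)cc1 | intermediate
12 | methyl (R)-2-(tert-butyldimethylsilyloxy)-3-[4-(triisopropylsilyloxy)phenyl]propanoate | COC(=O)[C@H](O[Si](C)(C)C(C)(C)C)Cc1ccc(O[Si](C(C)C)(C(C)C)C(C)C)cc1 | intermediate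
13 | (R)-2-(tert-butyldimethylsilyloxy)-3-[4-(triisopropylsilyloxy)phenyl]propanal | O=C[C@H](O[Si](C)(C)C(C)(C)C)Cc1ccc(O[Si](C(C)C)(C(C)C)C(C)C)cc1 | intermediate
14 | (2R,3S)-2-(tert-butyldimethylsilyloxy)-1-[4-(triisopropylsilyloxy)phenyl]hex-5-en-3-ol | C=CC[C@H](O)[C@H](O[Si](C)(C)C(C)(C)C)Cc1ccc(O[Si](C(C)C)(C(C)C)C(C)C)cc1 | intermediate
15 | (4S,5R)-5-(tert-butyldimethylsilyloxy)-6-[4-(triisopropylsilyloxy)phenyl]hexane-1,2,4-triol (both C2 epimers) | OCC(O)C[C@H](O)[C@H](O[Si](C)(C)C(C)(C)C)Cc1ccc(O[Si](C(C)C)(C(C)C)C(C)C)cc1 | intermediate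
16 | (3S,4R)-4-(tert-butyldimethylsilyloxy)-3-hydroxy-5-[4-(triisopropylsilyloxy)phenyl]pentanal | O=CC[C@H](O)[C@H](O[Si](C)(C)C(C)(C)C)Cc1ccc(O[Si](C(C)C)(C(C)C)C(C)C)cc1 | intermediate
17 | (1E,5S,6R)-6-(tert-butyldimethylsilyloxy)-5-hydroxy-1-[3-methoxy-4-(triisopropylsilyloxy)phenyl]-7-[4-(triisopropylsilyloxy)phenyl]hept-1-en-3-one | COc1cc(/C=C/C(=O)C[C@H](O)[C@H](O[Si](C)(C)C(C)(C)C)Cc2ccc(O[Si](C(C)C)(C(C)C)C(C)C)cc2)ccc1O[Si](C(C)C)(C(C)C)C(C)C | intermediate
18 | (2R,6S)-6-{(1R)-1-(tert-butyldimethylsilyloxy)-2-[4-(triisopropylsilyloxy)phenyl]ethyl}-2-[3-methoxy-4-(triisopropylsilyloxy)phenyl]tetrahydro-4H-pyran-4-one | COc1cc([C@H]2CC(=O)C[C@@H]([C@H](O[Si](C)(C)C(C)(C)C)Cc3ccc(O[Si](C(C)C)(C(C)C)C(C)C)cc3)O2)ccc1O[Si](C(C)C)(C(C)C)C(C)C | intermediate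
19 | (2R,4R,6S)-6-{(1R)-1-(tert-butyldimethylsilyloxy)-2-[4-(triisopropylsilyloxy)phenyl]ethyl}-2-[3-methoxy-4-(triisopropylsilyloxy)phenyl]tetrahydro-2H-pyran-4-ol | COc1cc([C@H]2C[C@@H](O)C[C@@H]([C@H](O[Si](C)(C)C(C)(C)C)Cc3ccc(O[Si](C(C)C)(C(C)C)C(C)C)cc3)O2)ccc1O[Si](C(C)C)(C(C)C)C(C)C | intermediate
20 | (2R,4R,6S)-2-(4-hydroxy-3-methoxyphenyl)-6-[(1R)-1-hydroxy-2-(4-hydroxyphenyl)ethyl]tetrahydro-2H-pyran-4-ol | COc1cc([C@H]2C[C@@H](O)C[C@@H]([C@H](O)Cc3ccc(O)cc3)O2)ccc1O | target

**Step count**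

Total step count: 14 (steps 1–5 aryl alkyne branch, steps 6–11 hydroxy aldehyde branch, steps 12–14 after the union).
Longest linear sequence: 9 steps (steps 6 to 14, from 7), that is 9 of 14.

**Steps most likely to fail**

Step 12 (the proposed new step). Possible failures are decarbonylation of 16, β-hydride elimination or retro-aldol cleavage of the rhodium alkoxide, 1,2-silyl migration from O-C1' to O-C6, rhodium-induced oligomerisation of alkyne 6, and branched instead of linear acyl transfer. The fallback uses only known chemistry; it sets out from 13 and 4 and comes back to the route at 17 and so at 18. Heck coupling of 4 with methyl vinyl ketone (Pd(OAc)2, P(o-tol)3, Et3N, MeCN, 90 °C) gives (E)-4-[3-methoxy-4-(triisopropylsilyloxy)phenyl]but-3-en-2-one F7. TMSOTf and Et3N in CH2Cl2 at 0 °C convert it into trimethyl{[(3E)-4-(3-methoxy-4-(triisopropylsilyloxy)phenyl)buta-1,3-dien-2-yl]oxy}silane F8. Mukaiyama aldol addition of F8 to aldehyde 13 (BF3·OEt2, CH2Cl2, −78 °C) proceeds under Felkin–Anh control, anti to the silyloxy group, and gives 17 after aqueous work-up. DBU (or Amberlyst 15 in CH2Cl2) then closes 17 to 18 by the same oxa-Michael addition as in step 12.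

Step 11. The β-hydroxy aldehyde 16 can dehydrate, oligomerise or undergo retro-aldol cleavage during cleavage and handling. The fallback avoids 16 altogether; it sets out from 14 and 4 and comes back at 19. Bromine–lithium exchange on 4 (n-BuLi, THF, −78 °C) gives [3-methoxy-4-(triisopropylsilyloxy)phenyl]lithium F4, which is formylated with DMF to 3-methoxy-4-(triisopropylsilyloxy)benzaldehyde F5. Prins cyclisation of homoallylic alcohol 14 with F5 (TFA, CH2Cl2, 0 °C) passes through a chair oxocarbenium ion with all substituents equatorial and gives (2R,4R,6S)-6-{(1R)-1-(tert-butyldimethylsilyloxy)-2-[4-(triisopropylsilyloxy)phenyl]ethyl}-2-[3-methoxy-4-(triisopropylsilyloxy)phenyl]tetrahydro-2H-pyran-4-yl trifluoroacetate F6. Methanolysis with NaHCO3 in MeOH gives 19, which continues with step 14.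

Step 7. The Grignard reagent may attack the ester of 9, or open the epoxide with poor regiocontrol. The fallback uses an epoxide without an ester; it sets out from 8 (through Grignard reagent 10) and comes back at 13. Reagent 10 (2.2 equiv) with CuI (10 mol %) opens unprotected (S)-glycidol (OC[C@H]1CO1) at C3 and gives (R)-3-[4-(triisopropylsilyloxy)phenyl]propane-1,2-diol F1. TBSCl and imidazole give (R)-1,2-bis(tert-butyldimethylsilyloxy)-3-[4-(triisopropylsilyloxy)phenyl]propane F2. HF·pyridine in THF–pyridine at 0 °C removes only the primary silyl group and gives (R)-2-(tert-butyldimethylsilyloxy)-3-[4-(triisopropylsilyloxy)phenyl]propan-1-ol F3. Dess–Martin periodinane with NaHCO3 in CH2Cl2 then gives aldehyde 13.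

Further compounds
F1 | step 7 | (R)-3-[4-(triisopropylsilyloxy)phenyl]propane-1,2-diol | OC[C@H](O)Cc1ccc(O[Si](C(C)C)(C(C)C)C(C)C)cc1
F2 | step 7 | (R)-1,2-bis(tert-butyldimethylsilyloxy)-3-[4-(triisopropylsilyloxy)phenyl]propane | CC(C)(C)[Si](C)(C)OC[C@H](O[Si](C)(C)C(C)(C)C)Cc1ccc(O[Si](C(C)C)(C(C)C)C(C)C)cc1
F3 | step 7 | (R)-2-(tert-butyldimethylsilyloxy)-3-[4-(triisopropylsilyloxy)phenyl]propan-1-ol | OC[C@H](O[Si](C)(C)C(C)(C)C)Cc1ccc(O[Si](C(C)C)(C(C)C)C(C)C)cc1
F4 | step 11 | [3-methoxy-4-(triisopropylsilyloxy)phenyl]lithium | [Li]c1ccc(O[Si](C(C)C)(C(C)C)C(C)C)c(OC)c1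
F5 | step 11 | 3-methoxy-4-(triisopropylsilyloxy)benzaldehyde | COc1cc(C=O)ccc1O[Si](C(C)C)(C(C)C)C(C)C
F6 | step 11 | (2R,4R,6S)-6-{(1R)-1-(tert-butyldimethylsilyloxy)-2-[4-(triisopropylsilyloxy)phenyl]ethyl}-2-[3-methoxy-4-(triisopropylsilyloxy)phenyl]tetrahydro-2H-pyran-4-yl trifluoroacetate | COc1cc([C@H]2C[C@@H](OC(=O)C(F)(F)F)C[C@@H]([C@H](O[Si](C)(C)C(C)(C)C)Cc3ccc(O[Si](C(C)C)(C(C)C)C(C)C)cc3)O2)ccc1O[Si](C(C)C)(C(C)C)C(C)C
F7 | step 12 | (E)-4-[3-methoxy-4-(triisopropylsilyloxy)phenyl]but-3-en-2-one | CC(=O)/C=C/c1ccc(O[Si](C(C)C)(C(C)C)C(C)C)c(OC)c1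
F8 | step 12 | trimethyl{[(3E)-4-(3-methoxy-4-(triisopropylsilyloxy)phenyl)buta-1,3-dien-2-yl]oxy}silane | C=C(O[Si](C)(C)C)/C=C/c1ccc(O[Si](C(C)C)(C(C)C)C(C)C)c(OC)c1
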